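**Plan** (atoms numbered as in 1-benzoxepine: O1, C2–C5, C5a, C6–C9, C9a)
1. Retrosynthesis of the oxepene: both C–Br bonds come from alcohols; the C2 CH2OH comes from hydroboration of a 2-methylene oxepine, itself from a seven-membered enoate lactone made by ring-closing metathesis (C3=C4) of a C9a methacrylate with a C5a allyl group.
2. Retrosynthesis of the carbocycle: C9a–O comes from Baeyer–Villiger oxidation of a C9a aldehyde and C7–OH from the epoxide of a C7=C8 cyclohexene; this cyclohex-3-ene acid is cut at C9–C9a and reconnected C7–O to a δ-lactone (ring: O, C=O, C9a, C5a, C6, C7) carrying a vinyl group (C8=C9) on C7.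
3. Enabling feature: C9a (quaternary, O-bearing) and C7 (heteroatom-bearing) are 1,4 across the cyclohexane with C8–C9 between them, so a C7–O–C(=O)–C9a lactone places the vinyl terminus C9 in a [3,3] array with the enolisable C9a.
4. Forward: (S)-pantolactone gives a vinyl-carbinol enal; Mukaiyama–Michael addition and lactonisation give the lactone; an Ireland–Claisen ring contraction closes the carbocycle; oxidation, hydride and bromide adjust it; ester, metathesis, methylenation, hydroboration and bromide close the oxepene.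
5. Stereochemistry: the C7 carbinol comes from pantolactone and C5a from the imidazolidinone catalyst; C9a is set by chirality transfer in the Claisen step, which erases C7; C7 is rebuilt by face-selective epoxidation, trans-diaxial hydride opening and SN2 bromide; C2 is set by hydroboration anti to the C9a methyl.

Key step: step 7

Remark: (S)-pantolactone, the imidazolidinone and Ph3P=CHCHO are taken as commercial; C-3 of the lactones is carried as an epimer mixture because it is planarised in step 7.

Step 1
Reactants: 1 (S)-pantolactone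
Product: 2 (3S)-4,4-dimethyloxolane-2,3-diol
Conditions: i-Bu2AlH (2.2 equiv), CH2Cl2, −78 °C; aq. potassium sodium tartrate
Reagents that add atoms: none
Why: Partial reduction of a γ-lactone by i-Bu2AlH at low temperature stops at the aluminium hemiacetal, so the lactol should form without touching the carbinol stereocenter.

Step 2
Reactants: 2 (3S)-4,4-dimethyloxolane-2,3-diol
Product: 3 (3R)-2,2-dimethylpent-4-ene-1,3-diol
Conditions: Ph3PCH3Br, KN(SiMe3)2 (3 equiv), THF, 0 °C → rt
Reagents that add atoms: methylenetriphenylphosphorane, C=P(c1ccccc1)(c1ccccc1)c1ccccc1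
Why: Wittig methylenation of the open hydroxy-aldehyde form of the lactol should give the vinyl carbinol with the stereocenter unchanged (the descriptor switches from S to R by priority only).

Step 3
Reactants: 3 (3R)-2,2-dimethylpent-4-ene-1,3-diol
Product: 5 (2E,5R)-5-hydroxy-4,4-dimethylhepta-2,6-dienal, via hydroxy aldehyde 4 (not isolated)
Conditions: TEMPO (10 mol %), PhI(OAc)2, CH2Cl2, rt; then Ph3P=CHCHO, toluene, 80 °C
Reagents that add atoms: (triphenylphosphoranylidene)acetaldehyde, O=CC=P(c1ccccc1)(c1ccccc1)c1ccccc1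
Why: Oxoammonium oxidation should pick the primary over the hindered secondary alcohol, and the stabilised ylide should then give the E-enal in a one-pot oxidation–Wittig sequence.

Step 4
Reactants: 6 S-ethyl propanethioate
Product: 7 (Z)-1-(ethylsulfanyl)-1-(trimethylsilyloxy)prop-1-ene
Conditions: LiN(i-Pr)2, THF, −78 °C; Me3SiCl
Reagents that add atoms: chlorotrimethylsilane, C[Si](C)(C)Cl
Why: Kinetic enolisation of the thioester and O-silylation should give the Z silyl ketene thioacetal, the usual nucleophile for iminium-catalysed Mukaiyama–Michael additions.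

Step 5
Reactants: 5 (2E,5R)-5-hydroxy-4,4-dimethylhepta-2,6-dienal; 7 (Z)-1-(ethylsulfanyl)-1-(trimethylsilyloxy)prop-1-ene
Product: 9 2-[(4R,6R)-6-ethenyl-3,5,5-trimethyl-2-oxooxan-4-yl]acetaldehyde, via hydroxy thioester 8 (not isolated)
Conditions: 7 (3 equiv), (2S,5S)-5-benzyl-2-tert-butyl-3-methylimidazolidin-4-one·CCl3CO2H (20 mol %), H2O (2 equiv), CH2Cl2, −50 °C; then AgOCOCF3, CH2Cl2, rt
Reagents that add atoms: none
Why: In this organocatalytic Mukaiyama–Michael addition the E-iminium ion of 5 is shielded on one face by the benzyl group of the (2S,5S) catalyst, so the ketene thioacetal should add to give the 3R adduct (C-2 is irrelevant), and silver-assisted thioester lactonisation onto the C-5 hydroxyl then closes the δ-lactone with side arm and vinyl cis.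

Step 6
Reactants: 9 2-[(4R,6R)-6-ethenyl-3,5,5-trimethyl-2-oxooxan-4-yl]acetaldehyde
Product: 10 (4R,6R)-6-ethenyl-3,5,5-trimethyl-4-(prop-2-en-1-yl)oxan-2-one
Conditions: Ph3PCH3Br, KN(SiMe3)2 (1.1 equiv), THF, −78 → 0 °C
Reagents that add atoms: methylenetriphenylphosphorane, C=P(c1ccccc1)(c1ccccc1)c1ccccc1
Why: Wittig methylenation should be chemoselective for the aldehyde over the lactone at low temperature and turns the side arm into the allyl group needed for the later metathesis.

Step 7
Reactants: 10 (4R,6R)-6-ethenyl-3,5,5-trimethyl-4-(prop-2-en-1-yl)oxan-2-one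
Product: 13 (1S,6S)-1,5,5-trimethyl-6-(prop-2-en-1-yl)cyclohex-3-ene-1-carboxylic acid, via silyl ketene acetal 11 (not isolated), via silyl ester 12 (not isolated)
Conditions: LiN(i-Pr)2, THF, −78 °C; t-BuMe2SiCl, HMPA, −78 °C → rt; toluene, 110 °C; then 1 M HCl, THF
Reagents that add atoms: none
Why: Ireland–Claisen rearrangement in its ring-contracting form: the only α-hydrogen of the lactone (C-3) is removed, the enolate is O-silylated, and the array C3=C2(OSi)–O1–C6–CH=CH2 undergoes a concerted [3,3] shift in which C-3 bonds to the vinyl terminus while O1–C6 breaks, so the lactone C–O bond is traded for the ring C–C bond and a silyl ester. The closest known reaction type is the Claisen rearrangement of silyl ketene acetals of alkenyl lactones to cycloalkene carboxylic acids. The cyclohexene ring (C-3, C-4, C-5, C-6 of the lactone and both vinyl carbons) is closed by this sigmatropic ring contraction through a boat-shaped bicyclic transition state, the only geometry the lactone allows, so it is not an exo or endo attack on a π bond. The new quaternary stereocenter is set by chirality transfer from the carbinol carbon C-6: the vinyl terminus can reach the ketene acetal only on the ring face to which it is tethered, and because the allyl arm at C-4 sits on the same face the carboxyl ends trans and the methyl cis to the allyl arm, which is the anti relation of the C-9a methyl and the C-5a hydrogen in the target (the descriptor of the ring CH changes from R to S by priority only). The step needs regioselective enolisation, secured by the single α-hydrogen, and the Claisen path must beat a Cope shift of the allyl arm onto the ketene acetal carbon, which the exothermic formation of the ester carbonyl should secure at 110 °C.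

Step 8
Reactants: 13 (1S,6S)-1,5,5-trimethyl-6-(prop-2-en-1-yl)cyclohex-3-ene-1-carboxylic acid
Product: 14 [(1S,6S)-1,5,5-trimethyl-6-(prop-2-en-1-yl)cyclohex-3-en-1-yl]methanol
Conditions: LiAlH4, THF, 0 → 65 °C
Reagents that add atoms: none
Why: Hydride reduction of the hindered acid should give the neopentyl primary alcohol and leave both alkenes and the stereocenters alone.

Step 9
Reactants: 14 [(1S,6S)-1,5,5-trimethyl-6-(prop-2-en-1-yl)cyclohex-3-en-1-yl]methanol
Product: 15 (1S,6S)-1,5,5-trimethyl-6-(prop-2-en-1-yl)cyclohex-3-ene-1-carbaldehyde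
Conditions: Dess–Martin periodinane, CH2Cl2, rt
Reagents that add atoms: none
Why: Mild hypervalent-iodine oxidation should give the aldehyde, which has no α-hydrogen and cannot epimerise.

Step 10
Reactants: 15 (1S,6S)-1,5,5-trimethyl-6-(prop-2-en-1-yl)cyclohex-3-ene-1-carbaldehyde
Product: 17 (1S,3S,4S,6R)-2,2,4-trimethyl-3-(prop-2-en-1-yl)-7-oxabicyclo[4.1.0]heptan-4-yl formate, via formate 16 (not isolated)
Conditions: mCPBA (2.3 equiv), CH2Cl2, 0 °C → rt
Reagents that add atoms: mCPBA, OOC(=O)c1cccc(Cl)c1
Why: Baeyer–Villiger oxidation of the α-quaternary aldehyde (the tertiary alkyl group migrates with retention, giving the formate of the tertiary alcohol) and Prilezhaev epoxidation of the ring alkene on the face away from the axial methyl groups should run in one flask, while the monosubstituted allyl alkene, the least nucleophilic π bond, should survive.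

Step 11
Reactants: 17 (1S,3S,4S,6R)-2,2,4-trimethyl-3-(prop-2-en-1-yl)-7-oxabicyclo[4.1.0]heptan-4-yl formate
Product: 18 (1S,2S,4R)-1,3,3-trimethyl-2-(prop-2-en-1-yl)cyclohexane-1,4-diol
Conditions: LiAlH4, THF, 0 → 65 °C
Reagents that add atoms: none
Why: Hydride should cleave the formate and open the epoxide trans-diaxially (Fürst–Plattner rule) at the carbon remote from the gem-dimethyl group, which leaves the secondary hydroxyl axial with R configuration.

Step 12
Reactants: 18 (1S,2S,4R)-1,3,3-trimethyl-2-(prop-2-en-1-yl)cyclohexane-1,4-diol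
Product: 19 (1S,2S,4S)-4-bromo-1,3,3-trimethyl-2-(prop-2-en-1-yl)cyclohexan-1-ol
Conditions: CBr4, PPh3, toluene, 0 → 60 °C
Reagents that add atoms: carbon tetrabromide, BrC(Br)(Br)Br
Why: In this Appel reaction the secondary alcohol should form the oxyphosphonium salt and bromide should displace it with inversion (SN2), turning the axial R carbinol into the equatorial S bromide, while the tertiary alcohol is too hindered to be activated.

Step 13
Reactants: 19 (1S,2S,4S)-4-bromo-1,3,3-trimethyl-2-(prop-2-en-1-yl)cyclohexan-1-ol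
Product: 20 (1S,2S,4S)-4-bromo-1,3,3-trimethyl-2-(prop-2-en-1-yl)cyclohexyl 2-methylprop-2-enoate
Conditions: LiN(SiMe3)2, THF, −78 °C; CH2=C(CH3)COCl, −78 → 0 °C
Reagents that add atoms: methacryloyl chloride, CC(=C)C(=O)Cl
Why: Acylation of the lithium alkoxide is the reliable way to esterify a hindered tertiary alcohol, and at −78 °C it should outrun transannular displacement of the bromide.

Step 14
Reactants: 20 (1S,2S,4S)-4-bromo-1,3,3-trimethyl-2-(prop-2-en-1-yl)cyclohexyl 2-methylprop-2-enoate
Product: 21 (5aS,7S,9aS)-7-bromo-3,6,6,9a-tetramethyl-5a,6,7,8,9,9a-hexahydro-1-benzoxepin-2(5H)-one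
Conditions: second-generation Grubbs catalyst (10 mol %), toluene (2 mM), 80 °C
Reagents that add atoms: none
Why: Ring-closing metathesis between the allyl group and the methacrylate, held gauche on trans-diequatorial positions of the chair, should form the seven-membered α-methyl enoate lactone with loss of ethene.

Step 15
Reactants: 21 (5aS,7S,9aS)-7-bromo-3,6,6,9a-tetramethyl-5a,6,7,8,9,9a-hexahydro-1-benzoxepin-2(5H)-one
Product: 22 (5aS,7S,9aS)-7-bromo-3,6,6,9a-tetramethyl-2-methylidene-2,5,5a,6,7,8,9,9a-octahydro-1-benzoxepine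
Conditions: Cp2TiMe2 (3 equiv), toluene, 70 °C, dark
Reagents that add atoms: dimethyltitanocene, C[Ti](C)(C1C=CC=C1)C1C=CC=C1
Why: Petasis methylenation should convert the lactone carbonyl into the exocyclic enol ether under non-acidic conditions that tolerate the secondary bromide.

Step 16
Reactants: 22 (5aS,7S,9aS)-7-bromo-3,6,6,9a-tetramethyl-2-methylidene-2,5,5a,6,7,8,9,9a-octahydro-1-benzoxepine
Product: 24 [(2R,5aS,7S,9aS)-7-bromo-3,6,6,9a-tetramethyl-2,5,5a,6,7,8,9,9a-octahydro-1-benzoxepin-2-yl]methanol, via alkylborane 23 (not isolated)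
Conditions: 9-BBN-H, THF, 0 °C → rt; then NaOH, H2O2, 0 °C
Reagents that add atoms: hydrogen peroxide, OO
Why: Hydroboration–oxidation of the exocyclic enol ether should put boron on the terminal carbon and deliver hydrogen to C-2 from the ring face anti to the axial C-9a methyl group, which sets 2R with the hydroxymethyl group cis to that methyl.

Step 17
Reactants: 24 [(2R,5aS,7S,9aS)-7-bromo-3,6,6,9a-tetramethyl-2,5,5a,6,7,8,9,9a-octahydro-1-benzoxepin-2-yl]methanol
Product: 25 Palisadin B
Conditions: CBr4, PPh3, CH2Cl2, 0 °C → rt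
Reagents that add atoms: carbon tetrabromide, BrC(Br)(Br)Br
Why: Appel bromination of the unhindered primary alcohol under neutral conditions should complete the target without touching the allylic ether or the secondary bromide.

**Compound list**
1 | (S)-pantolactone, (3S)-3-hydroxy-4,4-dimethyloxolan-2-one | CC1(C)COC(=O)[C@H]1O | starting material
2 | (3S)-4,4-dimethyloxolane-2,3-diol (lactol, both anomers) | CC1(C)COC(O)[C@H]1O | intermediate
3 | (3R)-2,2-dimethylpent-4-ene-1,3-diol | OCC(C)(C)[C@H](O)C=C | intermediate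
4 | (3R)-3-hydroxy-2,2-dimethylpent-4-enal | O=CC(C)(C)[C@H](O)C=C | intermediate
5 | (2E,5R)-5-hydroxy-4,4-dimethylhepta-2,6-dienal | O=C/C=C/C(C)(C)[C@H](O)C=C | intermediate
6 | S-ethyl propanethioate | CCC(=O)SCC | starting material
7 | (Z)-1-(ethylsulfanyl)-1-(trimethylsilyloxy)prop-1-ene | C/C=C(\SCC)O[Si](C)(C)C | intermediate
8 | S-ethyl (3R,5R)-5-hydroxy-2,4,4-trimethyl-3-(2-oxoethyl)hept-6-enethioate (C-2 epimers) | CCSC(=O)C(C)[C@@H](CC=O)C(C)(C)[C@H](O)C=C | intermediate
9 | 2-[(4R,6R)-6-ethenyl-3,5,5-trimethyl-2-oxooxan-4-yl]acetaldehyde (C-3 epimers; side arm and vinyl cis) | O=CC[C@@H]1C(C)C(=O)O[C@H](C=C)C1(C)C | intermediate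
10 | (4R,6R)-6-ethenyl-3,5,5-trimethyl-4-(prop-2-en-1-yl)oxan-2-one (C-3 epimers; allyl and vinyl cis) | C=CC[C@@H]1C(C)C(=O)O[C@H](C=C)C1(C)C | intermediate
11 | tert-butyl{[(4S,6R)-6-ethenyl-3,5,5-trimethyl-4-(prop-2-en-1-yl)-5,6-dihydro-4H-pyran-2-yl]oxy}dimethylsilane | C=CC[C@@H]1C(C)=C(O[Si](C)(C)C(C)(C)C)O[C@H](C=C)C1(C)C | intermediate
12 | tert-butyldimethylsilyl (1S,6S)-1,5,5-trimethyl-6-(prop-2-en-1-yl)cyclohex-3-ene-1-carboxylate | C=CC[C@H]1C(C)(C)C=CC[C@]1(C)C(=O)O[Si](C)(C)C(C)(C)C | intermediate
13 | (1S,6S)-1,5,5-trimethyl-6-(prop-2-en-1-yl)cyclohex-3-ene-1-carboxylic acid | C=CC[C@H]1C(C)(C)C=CC[C@]1(C)C(=O)O | intermediate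
14 | [(1S,6S)-1,5,5-trimethyl-6-(prop-2-en-1-yl)cyclohex-3-en-1-yl]methanol | C=CC[C@H]1C(C)(C)C=CC[C@]1(C)CO | intermediate
15 | (1S,6S)-1,5,5-trimethyl-6-(prop-2-en-1-yl)cyclohex-3-ene-1-carbaldehyde | C=CC[C@H]1C(C)(C)C=CC[C@]1(C)C=O | intermediate
16 | (1S,6S)-1,5,5-trimethyl-6-(prop-2-en-1-yl)cyclohex-3-en-1-yl formate | C=CC[C@H]1C(C)(C)C=CC[C@]1(C)OC=O | intermediate
17 | (1S,3S,4S,6R)-2,2,4-trimethyl-3-(prop-2-en-1-yl)-7-oxabicyclo[4.1.0]heptan-4-yl formate (epoxide cis to the formate oxygen) | C=CC[C@H]1C(C)(C)[C@@H]2O[C@@H]2C[C@]1(C)OC=O | intermediate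
18 | (1S,2S,4R)-1,3,3-trimethyl-2-(prop-2-en-1-yl)cyclohexane-1,4-diol | C=CC[C@H]1C(C)(C)[C@H](O)CC[C@]1(C)O | intermediate
19 | (1S,2S,4S)-4-bromo-1,3,3-trimethyl-2-(prop-2-en-1-yl)cyclohexan-1-ol | C=CC[C@H]1C(C)(C)[C@@H](Br)CC[C@]1(C)O | intermediate
20 | (1S,2S,4S)-4-bromo-1,3,3-trimethyl-2-(prop-2-en-1-yl)cyclohexyl 2-methylprop-2-enoate | C=CC[C@H]1C(C)(C)[C@@H](Br)CC[C@]1(C)OC(=O)C(C)=C | intermediate
21 | (5aS,7S,9aS)-7-bromo-3,6,6,9a-tetramethyl-5a,6,7,8,9,9a-hexahydro-1-benzoxepin-2(5H)-one | CC1=CC[C@H]2C(C)(C)[C@@H](Br)CC[C@]2(C)OC1=O | intermediate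
22 | (5aS,7S,9aS)-7-bromo-3,6,6,9a-tetramethyl-2-methylidene-2,5,5a,6,7,8,9,9a-octahydro-1-benzoxepine | CC1=CC[C@H]2C(C)(C)[C@@H](Br)CC[C@]2(C)OC1=C | intermediate
23 | 9-{[(2S,5aS,7S,9aS)-7-bromo-3,6,6,9a-tetramethyl-2,5,5a,6,7,8,9,9a-octahydro-1-benzoxepin-2-yl]methyl}-9-borabicyclo[3.3.1]nonane | CC1=CC[C@H]2C(C)(C)[C@@H](Br)CC[C@]2(C)O[C@H]1CB1C2CCCC1CCC2 | intermediate
24 | [(2R,5aS,7S,9aS)-7-bromo-3,6,6,9a-tetramethyl-2,5,5a,6,7,8,9,9a-octahydro-1-benzoxepin-2-yl]methanol | CC1=CC[C@H]2C(C)(C)[C@@H](Br)CC[C@]2(C)O[C@H]1CO | intermediate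
25 | Palisadin B, (2R,5aS,7S,9aS)-7-bromo-2-(bromomethyl)-3,6,6,9a-tetramethyl-2,5,5a,6,7,8,9,9a-octahydro-1-benzoxepine | CC1=CC[C@H]2C(C)(C)[C@@H](Br)CC[C@]2(C)O[C@H]1CBr | target

**Step count and risks**
Total steps: 17. Longest linear sequence: 16 steps (steps 1–3 and 5–17); step 4 prepares the nucleophile for step 5.

Step 12 (most at risk). E2 loss of the axial oxyphosphonium group with the anti-periplanar axial hydrogen at C-5, a 1,2-methyl shift from C-3, or activation of the free tertiary carbinol may outrun backside attack at the neopentyl carbon. The fallback takes the substitution out of the warm one-pot phosphonium manifold and splits it into two cold, separate events. It sets out from 18: Tf2O (1.05 equiv) and 2,6-di-tert-butylpyridine in CH2Cl2 at −78 °C should sulfonylate only the secondary hydroxyl to give (1R,3S,4S)-4-hydroxy-2,2,4-trimethyl-3-(prop-2-en-1-yl)cyclohexyl trifluoromethanesulfonate F1. Bu4NBr in toluene at −40 → 0 °C should then displace the triflate with inversion below the temperature at which elimination sets in. The route is rejoined at 19.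

Step 5. Conjugate addition at the β-carbon next to the quaternary centre may be slow, and facial selectivity may erode if catalyst control and the existing C-5 stereocenter are mismatched, which would give the trans lactone. The fallback replaces catalyst control by substrate control through a tether. It sets out from 5: methyl malonyl chloride and pyridine in CH2Cl2 should acylate the carbinol to give methyl (3R,5E)-4,4-dimethyl-7-oxohepta-1,5-dien-3-yl propanedioate F2. Cs2CO3 (0.2 equiv) in MeCN should trigger a reversible intramolecular Michael addition through a chair with the vinyl group and the new side arm both equatorial, giving the cis lactone methyl (4R,6R)-6-ethenyl-5,5-dimethyl-2-oxo-4-(2-oxoethyl)oxane-3-carboxylate F3. K2CO3 and MeI in acetone should C-methylate it to methyl (4S,6R)-6-ethenyl-3,5,5-trimethyl-2-oxo-4-(2-oxoethyl)oxane-3-carboxylate F4. Ph3P=CH2 in THF at −78 → 0 °C should give methyl (4S,6R)-6-ethenyl-3,5,5-trimethyl-2-oxo-4-(prop-2-en-1-yl)oxane-3-carboxylate F5. Krapcho demethoxycarbonylation (LiCl, wet DMSO, 140 °C) returns the route at 10.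

Step 10. The excess peracid may also epoxidise the allyl group, and without a directing group the ring alkene may be attacked from the wrong face. The fallback separates the two oxidations and directs the epoxidation. It sets out from 14: VO(acac)2 (5 mol %) and t-BuOOH in CH2Cl2 should deliver oxygen to the ring alkene on the face of the hydroxymethyl group, giving [(1S,3R,4S,6R)-2,2,4-trimethyl-3-(prop-2-en-1-yl)-7-oxabicyclo[4.1.0]heptan-4-yl]methanol F6. Dess–Martin periodinane should give (1S,3S,4S,6R)-2,2,4-trimethyl-3-(prop-2-en-1-yl)-7-oxabicyclo[4.1.0]heptane-4-carbaldehyde F7. mCPBA (1.1 equiv) then performs only the Baeyer–Villiger oxidation, and the route is rejoined at 17.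

Further compounds
F1 | step 12 | (1R,3S,4S)-4-hydroxy-2,2,4-trimethyl-3-(prop-2-en-1-yl)cyclohexyl trifluoromethanesulfonate | C=CC[C@H]1C(C)(C)[C@H](OS(=O)(=O)C(F)(F)F)CC[C@]1(C)O
F2 | step 5 | methyl (3R,5E)-4,4-dimethyl-7-oxohepta-1,5-dien-3-yl propanedioate | O=C/C=C/C(C)(C)[C@H](OC(=O)CC(=O)OC)C=C
F3 | step 5 | methyl (4R,6R)-6-ethenyl-5,5-dimethyl-2-oxo-4-(2-oxoethyl)oxane-3-carboxylate (C-3 epimers) | O=CC[C@@H]1C(C(=O)OC)C(=O)O[C@H](C=C)C1(C)C
F4 | step 5 | methyl (4S,6R)-6-ethenyl-3,5,5-trimethyl-2-oxo-4-(2-oxoethyl)oxane-3-carboxylate (C-3 epimers) | O=CC[C@@H]1C(C)(C(=O)OC)C(=O)O[C@H](C=C)C1(C)C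
F5 | step 5 | methyl (4S,6R)-6-ethenyl-3,5,5-trimethyl-2-oxo-4-(prop-2-en-1-yl)oxane-3-carboxylate (C-3 epimers) | C=CC[C@@H]1C(C)(C(=O)OC)C(=O)O[C@H](C=C)C1(C)C
F6 | step 10 | [(1S,3R,4S,6R)-2,2,4-trimethyl-3-(prop-2-en-1-yl)-7-oxabicyclo[4.1.0]heptan-4-yl]methanol | C=CC[C@H]1C(C)(C)[C@@H]2O[C@@H]2C[C@]1(C)CO
F7 | step 10 | (1S,3S,4S,6R)-2,2,4-trimethyl-3-(prop-2-en-1-yl)-7-oxabicyclo[4.1.0]heptane-4-carbaldehyde | C=CC[C@H]1C(C)(C)[C@@H]2O[C@@H]2C[C@]1(C)C=O
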